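**Retrosynthetic overview**
- Last bond: C9–C10, closing the ten-membered ring (second ring) by an intramolecular nickel-catalysed α-hydroxy C–H alkenylation of a primary alcohol with a (Z)-vinyl iodide.
- First ring: the cis-γ-lactone, formed together with the C6–C7 bond by chromium-catalysed asymmetric 2-(methoxycarbonyl)allylation/lactonisation that joins a West enal and an East allyl bromide; C11 then comes from copper hydride reduction of the exocyclic methylene.
- West enal: crossed aldol condensation, catalytic asymmetric acetate aldol (C3), Stork–Zhao olefination (Z C1=C10 iodide), acylation with (R)-2-methylbutanoyl chloride.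
- East bromide: propane-1,3-diol → aldehyde → Morita–Baylis–Hillman adduct → (Z)-allyl bromide.

Assumption: locants C1–C15 are germacranolide locants (C3 acyloxy carbon, C6 lactone O–CH, C7 ring-fusion CH, C9 carbinol, C11/C12 lactone α-carbon and carbonyl, C13/C14/C15 the methyls on C11/C10/C4); the target is read as the cis-fused lactone (3S,6R,7S,9S,11R) with a 1(10)Z,4E diene and an (R)-2-methylbutanoate; (R)-2-methylbutanoic acid and 60% aqueous 2,2-dimethoxyacetaldehyde are taken as commercial.

**Route**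

Step 1
Reactants: 1 2,2-dimethoxyacetaldehyde; 2 propanal
Product: 3 (2E)-4,4-dimethoxy-2-methylbut-2-enal
Conditions: 1 (60% aq.), piperidine/AcOH (10 mol% each), toluene, 50 °C, slow addition of 2
Reagents that add atoms: none
Why: Amine/acid-catalysed crossed aldol condensation (the enamine of propanal adds to the more electrophilic glyoxal monoacetal) and dehydration give the conjugated enal with the thermodynamically preferred E geometry, which fixes the C4=C5 alkene.

Step 2
Reactants: 4 methyl acetate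
Product: 5 [(1-methoxyethenyl)oxy]trimethylsilane
Conditions: LiN(i-Pr)2, THF, −78 °C; Me3SiCl, −78 °C → rt
Reagents that add atoms: chlorotrimethylsilane C[Si](C)(C)Cl
Why: Kinetic lithium enolate formation and O-silylation give the ketene silyl acetal used as the acetate nucleophile in the Mukaiyama aldol.

Step 3
Reactants: 3 (2E)-4,4-dimethoxy-2-methylbut-2-enal; 5 [(1-methoxyethenyl)oxy]trimethylsilane
Product: 7 methyl (3S,4E)-3-hydroxy-6,6-dimethoxy-4-methylhex-4-enoate, via O-trimethylsilyl aldol adduct 6 (not isolated)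
Conditions: Ti(OiPr)4 (2 mol%), binaphthyl aminophenol Schiff-base ligand (2 mol%, antipode chosen for Si-face addition), 3,5-di-tert-butylsalicylic acid (2 mol%), Et2O, −10 °C; then K2CO3 (cat.), MeOH, 0 °C
Reagents that add atoms: none
Why: Carreira-type catalytic asymmetric Mukaiyama acetate aldol in which the chiral tetravalent titanium Lewis acid activates the enal for 1,2-addition on its Si face and so sets C3 (S) without ionising the distant acetal; mild methanolysis removes the transferred silyl group.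

Step 4
Reactants: 7 methyl (3S,4E)-3-hydroxy-6,6-dimethoxy-4-methylhex-4-enoate
Product: 8 methyl (3S,4E)-3-[(tert-butyldimethylsilyl)oxy]-6,6-dimethoxy-4-methylhex-4-enoate
Conditions: TBSCl, imidazole, DMF, rt
Reagents that add atoms: tert-butyldimethylsilyl chloride CC(C)(C)[Si](C)(C)Cl
Why: Imidazole-promoted O-silylation protects the C3 hydroxyl under non-acidic conditions that leave the acetal intact.

Step 5
Reactants: 8 methyl (3S,4E)-3-[(tert-butyldimethylsilyl)oxy]-6,6-dimethoxy-4-methylhex-4-enoate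
Product: 9 (3S,4E)-3-[(tert-butyldimethylsilyl)oxy]-6,6-dimethoxy-4-methylhex-4-enal
Conditions: i-Bu2AlH (1.1 equiv), CH2Cl2, −78 °C; aq. potassium sodium tartrate
Reagents that add atoms: none
Why: Partial ester reduction, in which the tetrahedral aluminium hemiacetal is stable at −78 °C and releases the β-silyloxy aldehyde only on work-up, while the acetal and alkene do not react.

Step 6
Reactants: 10 iodoethane
Product: 11 ethyltriphenylphosphonium iodide
Conditions: PPh3, toluene, 110 °C
Reagents that add atoms: triphenylphosphine c1ccc(cc1)P(c1ccccc1)c1ccccc1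
Why: SN2 quaternisation of the phosphine gives the Wittig salt that carries C10 and C14.

Step 7
Reactants: 9 (3S,4E)-3-[(tert-butyldimethylsilyl)oxy]-6,6-dimethoxy-4-methylhex-4-enal; 11 ethyltriphenylphosphonium iodide
Product: 15 tert-butyl{[(2E,4S,6Z)-7-iodo-1,1-dimethoxy-3-methylocta-2,6-dien-4-yl]oxy}dimethylsilane, via ethylidenetriphenylphosphorane 12 (not isolated), via (1-iodoethyl)triphenylphosphonium iodide 13 (not isolated), via (1-iodoethylidene)triphenylphosphorane 14 (not isolated)
Conditions: n-BuLi, THF, 0 °C; I2, −78 °C; NaN(SiMe3)2, −20 °C; then 9, −78 °C → rt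
Reagents that add atoms: iodine II
Why: Stork–Zhao olefination (Wittig reaction of an α-iodo ylide made by iodination and re-deprotonation of the ethylidene ylide), whose kinetically formed cis-oxaphosphetane puts iodine cis to the chain and gives the (Z)-2-iodo-2-alkene that becomes the cis C1=C10 ring alkene.

Step 8
Reactants: 15 tert-butyl{[(2E,4S,6Z)-7-iodo-1,1-dimethoxy-3-methylocta-2,6-dien-4-yl]oxy}dimethylsilane
Product: 16 (2E,4S,6Z)-7-iodo-1,1-dimethoxy-3-methylocta-2,6-dien-4-ol
Conditions: Bu4NF, THF, 0 °C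
Reagents that add atoms: none
Why: Fluoride desilylation frees the C3 hydroxyl while the acetal is kept, because unmasking the aldehyde first would give a 4-hydroxy enal prone to furan formation.

Step 9
Reactants: 17 (2R)-2-methylbutanoic acid
Product: 18 (2R)-2-methylbutanoyl chloride
Conditions: (COCl)2, DMF (cat.), CH2Cl2, 0 °C → rt
Reagents that add atoms: oxalyl chloride O=C(Cl)C(Cl)=O
Why: Vilsmeier-catalysed acyl chloride formation proceeds without base, so the α-stereocentre is not epimerised.

Step 10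
Reactants: 16 (2E,4S,6Z)-7-iodo-1,1-dimethoxy-3-methylocta-2,6-dien-4-ol; 18 (2R)-2-methylbutanoyl chloride
Product: 19 (2E,4S,6Z)-7-iodo-1,1-dimethoxy-3-methylocta-2,6-dien-4-yl (2R)-2-methylbutanoate
Conditions: pyridine, DMAP (5 mol%), CH2Cl2, 0 °C
Reagents that add atoms: none
Why: Nucleophilic acyl substitution (pyridine/DMAP acylation) installs the side-chain ester with retention at both stereocentres, since neither the C3–O bond nor the acyl α-C–H is touched by the weak base.

Step 11
Reactants: 19 (2E,4S,6Z)-7-iodo-1,1-dimethoxy-3-methylocta-2,6-dien-4-yl (2R)-2-methylbutanoate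
Product: 20 (2E,4S,6Z)-7-iodo-3-methyl-1-oxoocta-2,6-dien-4-yl (2R)-2-methylbutanoate
Conditions: PPTS (10 mol%), acetone/H2O (10:1), rt
Reagents that add atoms: water O
Why: Mild acid-catalysed hydrolysis of the allylic dimethyl acetal unmasks the E enal (C6) without cleaving the allylic ester.

Step 12
Reactants: 21 propane-1,3-diol
Product: 22 3-[(tert-butyldimethylsilyl)oxy]propan-1-ol
Conditions: NaH (1.0 equiv), THF, 0 °C → rt; TBSCl
Reagents that add atoms: tert-butyldimethylsilyl chloride CC(C)(C)[Si](C)(C)Cl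
Why: O-silylation of the sparingly soluble monosodium alkoxide differentiates the two hydroxyls.

Step 13
Reactants: 22 3-[(tert-butyldimethylsilyl)oxy]propan-1-ol
Product: 23 3-[(tert-butyldimethylsilyl)oxy]propanal
Conditions: TEMPO (10 mol%), PhI(OAc)2 (1.1 equiv), CH2Cl2, rt
Reagents that add atoms: none
Why: Oxoammonium (TEMPO) oxidation of the primary alcohol stops at the aldehyde and tolerates the silyl ether.

Step 14
Reactants: 23 3-[(tert-butyldimethylsilyl)oxy]propanal; 24 methyl acrylate
Product: 25 methyl 5-[(tert-butyldimethylsilyl)oxy]-3-hydroxy-2-methylidenepentanoate (racemic)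
Conditions: DABCO (0.5 equiv), neat, rt, 5 d
Reagents that add atoms: none
Why: Morita–Baylis–Hillman reaction joins C7 to C11; the racemic carbinol centre is destroyed in the next step.

Step 15
Reactants: 25 methyl 5-[(tert-butyldimethylsilyl)oxy]-3-hydroxy-2-methylidenepentanoate
Product: 26 methyl (2Z)-2-(bromomethyl)-5-[(tert-butyldimethylsilyl)oxy]pent-2-enoate
Conditions: NBS, Me2S, CH2Cl2, 0 °C → rt
Reagents that add atoms: N-bromosuccinimide O=C1CCC(=O)N1Br
Why: Corey–Kim-type activation of the allylic alcohol followed by SN2' attack of bromide gives the rearranged primary allyl bromide with the side chain trans to the ester, the geometry needed for a syn allylation.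

Step 16
Reactants: 20 (2E,4S,6Z)-7-iodo-3-methyl-1-oxoocta-2,6-dien-4-yl (2R)-2-methylbutanoate; 26 methyl (2Z)-2-(bromomethyl)-5-[(tert-butyldimethylsilyl)oxy]pent-2-enoate
Product: 29 (1E,3S,5Z)-1-[(2S,3S)-3-{2-[(tert-butyldimethylsilyl)oxy]ethyl}-4-methylidene-5-oxooxolan-2-yl]-6-iodo-2-methylhepta-1,5-dien-3-yl (2R)-2-methylbutanoate, via O-trimethylsilyl syn adduct 27 (not isolated), via syn hydroxy ester 28 (not isolated)
Conditions: CrCl2 (10 mol%, nickel-free), 3,6-di-tert-butyl-1,8-bis(4-isopropyl-4,5-dihydrooxazol-2-yl)carbazole (12 mol%, antipode chosen for Re-face addition), Mn (2 equiv), Me3SiCl (1.2 equiv), Et3N (20 mol%), THF, rt; then p-TsOH·H2O (10 mol%), CH2Cl2, rt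
Reagents that add atoms: none
Why: Chromium-catalysed asymmetric Nozaki–Hiyama–Kishi-type 2-(alkoxycarbonyl)allylation then lactonisation, in which the allylchromium (side chain cis to CH2Cr) adds through a chair transition state to give the syn adduct and the chiral ligand directs it to the Re face of the enal, setting C6 and C7 before acid closes the cis-γ-lactone; without nickel the vinyl iodide is inert to divalent chromium.

Step 17
Reactants: 29 (1E,3S,5Z)-1-[(2S,3S)-3-{2-[(tert-butyldimethylsilyl)oxy]ethyl}-4-methylidene-5-oxooxolan-2-yl]-6-iodo-2-methylhepta-1,5-dien-3-yl (2R)-2-methylbutanoate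
Product: 30 (1E,3S,5Z)-1-[(2R,3S,4R)-3-{2-[(tert-butyldimethylsilyl)oxy]ethyl}-4-methyl-5-oxooxolan-2-yl]-6-iodo-2-methylhepta-1,5-dien-3-yl (2R)-2-methylbutanoate
Conditions: [(PPh3)CuH]6 (5 mol% Cu), (EtO)2MeSiH (1.5 equiv), t-BuOH (1.5 equiv), toluene, −20 → 0 °C
Reagents that add atoms: none
Why: Copper hydride conjugate reduction of the α-methylene lactone, whose copper enolate is protonated by t-BuOH on the convex face anti to the C7 side chain and the C6 alkenyl group, placing H11 cis to H7 and giving (11R); isolated alkenes, esters and the vinyl iodide are not reduced.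

Step 18
Reactants: 30 (1E,3S,5Z)-1-[(2R,3S,4R)-3-{2-[(tert-butyldimethylsilyl)oxy]ethyl}-4-methyl-5-oxooxolan-2-yl]-6-iodo-2-methylhepta-1,5-dien-3-yl (2R)-2-methylbutanoate
Product: 31 (1E,3S,5Z)-1-[(2R,3S,4R)-3-(2-hydroxyethyl)-4-methyl-5-oxooxolan-2-yl]-6-iodo-2-methylhepta-1,5-dien-3-yl (2R)-2-methylbutanoate
Conditions: HF·pyridine, THF/pyridine, 0 °C → rt
Reagents that add atoms: none
Why: Acidic fluoride desilylation of the primary silyl ether leaves both esters, the vinyl iodide and the epimerisable C11 centre untouched.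

Step 19
Reactants: 31 (1E,3S,5Z)-1-[(2R,3S,4R)-3-(2-hydroxyethyl)-4-methyl-5-oxooxolan-2-yl]-6-iodo-2-methylhepta-1,5-dien-3-yl (2R)-2-methylbutanoate
Product: 32 (3R,3aS,5S,6Z,9S,10E,11aR)-5-hydroxy-3,6,10-trimethyl-2-oxo-2,3,3a,4,5,8,9,11a-octahydrocyclodeca[b]furan-9-yl (2R)-2-methylbutanoate (CNP0276536.2)
Conditions: [Ir(dF(CF3)ppy)2(dtbbpy)]PF6 (2 mol%), NiBr2(dme) (10 mol%), 4,4'-dibenzyl-2,2'-bis(2-oxazoline) (12 mol%, antipode to be matched to C9 S), quinuclidine (1.5 equiv), ZnCl2 (1.5 equiv), DMSO (2 mM), 450 nm LEDs, rt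
Reagents that add atoms: none
Why: Proposed new method: intramolecular nickel-catalysed α-hydroxy C(sp3)–H alkenylation, in which photo-oxidised quinuclidine abstracts the hydridic C9–H of the ZnCl2-activated primary alcohol, the α-hydroxyalkyl radical is captured by the tethered (Z)-alkenyl divalent nickel species formed by oxidative addition of zerovalent nickel into the C10–I bond (geometry retained), and reductive elimination from trivalent nickel closes the ten-membered ring and sets C9 (S) under the chiral bis(oxazoline) ligand and the cis-lactone-constrained tether; the closest known reaction type is the intermolecular photoredox/hydrogen-atom-transfer/nickel α-arylation of free alcohols with aryl halides, which has not been shown for alkenyl iodides, for ring closure or for medium rings.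

**Compound list**
1 | 2,2-dimethoxyacetaldehyde | COC(OC)C=O | starting material
2 | propanal | CCC=O | starting material
3 | (2E)-4,4-dimethoxy-2-methylbut-2-enal | COC(OC)/C=C(\C)C=O | intermediate
4 | methyl acetate | COC(C)=O | starting material
5 | [(1-methoxyethenyl)oxy]trimethylsilane | COC(=C)O[Si](C)(C)C | intermediate
6 | methyl (3S,4E)-6,6-dimethoxy-4-methyl-3-[(trimethylsilyl)oxy]hex-4-enoate | COC(=O)C[C@H](O[Si](C)(C)C)/C(C)=C/C(OC)OC | intermediate
7 | methyl (3S,4E)-3-hydroxy-6,6-dimethoxy-4-methylhex-4-enoate | COC(=O)C[C@H](O)/C(C)=C/C(OC)OC | intermediate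
8 | methyl (3S,4E)-3-[(tert-butyldimethylsilyl)oxy]-6,6-dimethoxy-4-methylhex-4-enoate | COC(=O)C[C@H](O[Si](C)(C)C(C)(C)C)/C(C)=C/C(OC)OC | intermediate
9 | (3S,4E)-3-[(tert-butyldimethylsilyl)oxy]-6,6-dimethoxy-4-methylhex-4-enal | O=CC[C@H](O[Si](C)(C)C(C)(C)C)/C(C)=C/C(OC)OC | intermediate
10 | iodoethane | CCI | starting material
11 | ethyltriphenylphosphonium iodide | CC[P+](c1ccccc1)(c1ccccc1)c1ccccc1.[I-] | intermediate
12 | ethylidenetriphenylphosphorane | CC=P(c1ccccc1)(c1ccccc1)c1ccccc1 | intermediate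
13 | (1-iodoethyl)triphenylphosphonium iodide | CC(I)[P+](c1ccccc1)(c1ccccc1)c1ccccc1.[I-] | intermediate
14 | (1-iodoethylidene)triphenylphosphorane | CC(I)=P(c1ccccc1)(c1ccccc1)c1ccccc1 | intermediate
15 | tert-butyl{[(2E,4S,6Z)-7-iodo-1,1-dimethoxy-3-methylocta-2,6-dien-4-yl]oxy}dimethylsilane | C/C(I)=C/C[C@H](O[Si](C)(C)C(C)(C)C)/C(C)=C/C(OC)OC | intermediate
16 | (2E,4S,6Z)-7-iodo-1,1-dimethoxy-3-methylocta-2,6-dien-4-ol | C/C(I)=C/C[C@H](O)/C(C)=C/C(OC)OC | intermediate
17 | (2R)-2-methylbutanoic acid | CC[C@@H](C)C(=O)O | starting material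
18 | (2R)-2-methylbutanoyl chloride | CC[C@@H](C)C(=O)Cl | intermediate
19 | (2E,4S,6Z)-7-iodo-1,1-dimethoxy-3-methylocta-2,6-dien-4-yl (2R)-2-methylbutanoate | CC[C@@H](C)C(=O)O[C@@H](C/C=C(/C)I)/C(C)=C/C(OC)OC | intermediate
20 | (2E,4S,6Z)-7-iodo-3-methyl-1-oxoocta-2,6-dien-4-yl (2R)-2-methylbutanoate | CC[C@@H](C)C(=O)O[C@@H](C/C=C(/C)I)/C(C)=C/C=O | intermediate
21 | propane-1,3-diol | OCCCO | starting material
22 | 3-[(tert-butyldimethylsilyl)oxy]propan-1-ol | OCCCO[Si](C)(C)C(C)(C)C | intermediate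
23 | 3-[(tert-butyldimethylsilyl)oxy]propanal | O=CCCO[Si](C)(C)C(C)(C)C | intermediate
24 | methyl acrylate | COC(=O)C=C | starting material
25 | methyl 5-[(tert-butyldimethylsilyl)oxy]-3-hydroxy-2-methylidenepentanoate (racemic) | COC(=O)C(=C)C(O)CCO[Si](C)(C)C(C)(C)C | intermediate
26 | methyl (2Z)-2-(bromomethyl)-5-[(tert-butyldimethylsilyl)oxy]pent-2-enoate | COC(=O)/C(CBr)=C/CCO[Si](C)(C)C(C)(C)C | intermediate
27 | methyl (3S,4S,5E,7S,9Z)-3-{2-[(tert-butyldimethylsilyl)oxy]ethyl}-10-iodo-6-methyl-2-methylidene-7-{[(2R)-2-methylbutanoyl]oxy}-4-[(trimethylsilyl)oxy]undeca-5,9-dienoate | CC[C@@H](C)C(=O)O[C@@H](C/C=C(/C)I)/C(C)=C/[C@H](O[Si](C)(C)C)[C@@H](CCO[Si](C)(C)C(C)(C)C)C(=C)C(=O)OC | intermediate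
28 | methyl (3S,4S,5E,7S,9Z)-3-{2-[(tert-butyldimethylsilyl)oxy]ethyl}-4-hydroxy-10-iodo-6-methyl-2-methylidene-7-{[(2R)-2-methylbutanoyl]oxy}undeca-5,9-dienoate | CC[C@@H](C)C(=O)O[C@@H](C/C=C(/C)I)/C(C)=C/[C@H](O)[C@@H](CCO[Si](C)(C)C(C)(C)C)C(=C)C(=O)OC | intermediate
29 | (1E,3S,5Z)-1-[(2S,3S)-3-{2-[(tert-butyldimethylsilyl)oxy]ethyl}-4-methylidene-5-oxooxolan-2-yl]-6-iodo-2-methylhepta-1,5-dien-3-yl (2R)-2-methylbutanoate | CC[C@@H](C)C(=O)O[C@@H](C/C=C(/C)I)/C(C)=C/[C@@H]1OC(=O)C(=C)[C@@H]1CCO[Si](C)(C)C(C)(C)C | intermediate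
30 | (1E,3S,5Z)-1-[(2R,3S,4R)-3-{2-[(tert-butyldimethylsilyl)oxy]ethyl}-4-methyl-5-oxooxolan-2-yl]-6-iodo-2-methylhepta-1,5-dien-3-yl (2R)-2-methylbutanoate | CC[C@@H](C)C(=O)O[C@@H](C/C=C(/C)I)/C(C)=C/[C@@H]1OC(=O)[C@H](C)[C@@H]1CCO[Si](C)(C)C(C)(C)C | intermediate
31 | (1E,3S,5Z)-1-[(2R,3S,4R)-3-(2-hydroxyethyl)-4-methyl-5-oxooxolan-2-yl]-6-iodo-2-methylhepta-1,5-dien-3-yl (2R)-2-methylbutanoate | CC[C@@H](C)C(=O)O[C@@H](C/C=C(/C)I)/C(C)=C/[C@@H]1OC(=O)[C@H](C)[C@@H]1CCO | intermediate
32 | (3R,3aS,5S,6Z,9S,10E,11aR)-5-hydroxy-3,6,10-trimethyl-2-oxo-2,3,3a,4,5,8,9,11a-octahydrocyclodeca[b]furan-9-yl (2R)-2-methylbutanoate | CC[C@@H](C)C(=O)O[C@H]1C/C=C(/C)[C@@H](O)C[C@@H]2[C@H](/C=C/1C)OC(=O)[C@@H]2C | target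

**Step count and risks**

Total step count: 19. Longest linear sequence: 12 steps (steps 1, 3, 4, 5, 7, 8, 10, 11, 16, 17, 18, 19).

The three steps most likely to fail are 19, 16 and 17.

For step 19 (the proposed new method), the risks are slow radical capture in a ten-membered transition state, hydrogen abstraction at allylic sites, nickel insertion into the allylic C–O bonds and poor control at C9. The fallback sets out from 31 and comes back at 32. Dess–Martin oxidation (NaHCO3, CH2Cl2, 0 °C) gives the aldehyde (1E,3S,5Z)-6-iodo-2-methyl-1-[(2R,3S,4R)-4-methyl-5-oxo-3-(2-oxoethyl)oxolan-2-yl]hepta-1,5-dien-3-yl (2R)-2-methylbutanoate F3. F3 is then cyclised by the established nickel/chromium Nozaki–Hiyama–Kishi reaction (CrCl2 6 equiv, NiCl2 2 mol%, DMSO/THF, 2 mM, rt), or by its catalytic asymmetric variant with a chiral sulfonamide ligand, CrCl2 (cat.), Mn and Cp2ZrCl2, to give 32.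

For step 16, the risks are insufficient enantiocontrol by the chromium catalyst on a γ-substituted ester-bearing allyl bromide, and a syn/anti mixture. The fallback sets out from 25 (with 20) and comes back at 29, replacing allylchromium by allylboron chemistry. 25 is acetylated (Ac2O, DMAP, pyridine) to methyl 3-acetoxy-5-[(tert-butyldimethylsilyl)oxy]-2-methylidenepentanoate F1. SN2' borylation (B2pin2, CuCl 10 mol%, LiCl, KOAc, DMF) then gives methyl (2E)-5-[(tert-butyldimethylsilyl)oxy]-2-[(4,4,5,5-tetramethyl-1,3,2-dioxaborolan-2-yl)methyl]pent-2-enoate F2. Chiral phosphoric acid-catalysed allylboration of 20 with F2 (TRIP antipode chosen for Re-face attack, toluene, −30 °C; closed chair transition state, side chain cis to CH2B gives syn) delivers 28, which is lactonised with p-TsOH to 29.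

For step 17, the risk is a low diastereomer ratio at C11 or epimerisation of the kinetic all-cis lactone. The fallback sets out from 29 and comes back at 30. Homogeneous hydrogenation (H2 1 atm, RhCl(PPh3)3 5 mol%, benzene/EtOH, rt) saturates only the conjugated 1,1-disubstituted exocyclic alkene and delivers both hydrogens from the convex face without forming an enolate. This fallback makes no new compound: none F0.

Further compounds
F1 | step 16 | methyl 3-acetoxy-5-[(tert-butyldimethylsilyl)oxy]-2-methylidenepentanoate | COC(=O)C(=C)C(OC(C)=O)CCO[Si](C)(C)C(C)(C)C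
F2 | step 16 | methyl (2E)-5-[(tert-butyldimethylsilyl)oxy]-2-[(4,4,5,5-tetramethyl-1,3,2-dioxaborolan-2-yl)methyl]pent-2-enoate | COC(=O)/C(CB1OC(C)(C)C(C)(C)O1)=C/CCO[Si](C)(C)C(C)(C)C
F0 | step 17 | none | none
F3 | step 19 | (1E,3S,5Z)-6-iodo-2-methyl-1-[(2R,3S,4R)-4-methyl-5-oxo-3-(2-oxoethyl)oxolan-2-yl]hepta-1,5-dien-3-yl (2R)-2-methylbutanoate | CC[C@@H](C)C(=O)O[C@@H](C/C=C(/C)I)/C(C)=C/[C@@H]1OC(=O)[C@H](C)[C@@H]1CC=O
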